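**Retrosynthetic overview**
1. The benzil is cut on both sides of its C2O2 unit. The chromene C6 (as aryllithium), 1,4-dimethylpiperazine-2,3-dione and 4-(methoxymethoxy)phenyllithium are joined in one flask, and MOM removal ends the route.
2. Key disconnection: ring A and the pyran ring are taken apart together. O1–C2 comes from oxa-6π closure of an o-quinone methide, and C8a–C4a, C5–C6 and C8–C8a come from a Danheiser benzannulation. This leads back to 3-methoxy-4-prenylcyclobutenone and the siloxyalkyne i-Pr3SiO–C≡C–CH(OMe)–CH=CMe2.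
3. Enabling feature: the three ring A oxygens are mutually meta, with O1 on C8a, the pyran carbon C4 on the neighbouring C4a and the next oxygen on C5. This is the OH / carbon substituent / O-silyl triad that a cyclobutenone–siloxyalkyne benzannulation lays down, and O1–C8a–C4a–C4–C3–C2 is then a latent 1-oxatriene.
4. Ring order: ring A first (6π electrocyclization), the pyran ring second (oxa-6π), both in the same flask. Ring B is bought.
5. Fragments: the cyclobutenone comes from prenylketene and methoxyethyne by (2+2) cycloaddition. The siloxyalkyne comes from 3-methylbut-2-enal, HC≡CMgBr and MeI, then acetylide oxidation and O-silylation.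

Key step: step 7

Assumption: 4, 23 and 24 are taken as purchasable. The target is achiral, so all stereocentres of intermediates (7, 10, 11, 14, 16, 18, 26, 28) are carried as racemates or mixtures and vanish later.

**Step 1**
Reactants: 1 2-chloro-1,1-dimethoxyethane
Product: 3 methoxyethyne, via sodium methoxyacetylide 2 (not isolated)
Conditions: NaNH2 (3 equiv), NH3(l), −33 °C; cold sat. aq. NaCl; distil into a cold trap
Reagents that add atoms: none
Why: Base-induced double elimination (loss of MeOH, then of HCl) from the chloroacetal should give acetylide 2, which is protonated on quenching, as in the standard alkoxyacetylene preparation.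

**Step 2**
Reactants: 4 5-methylhex-4-enoic acid
Product: 5 5-methylhex-4-enoyl chloride
Conditions: (COCl)2, cat. DMF, CH2Cl2, 0 °C → rt
Reagents that add atoms: oxalyl chloride, O=C(Cl)C(=O)Cl
Why: This is standard acid chloride formation through the chloroiminium species, and the trisubstituted alkene should be untouched under these cold, short conditions.

**Step 3**
Reactants: 5 5-methylhex-4-enoyl chloride, 3 methoxyethyne
Product: 7 rac-3-methoxy-4-(3-methylbut-2-en-1-yl)cyclobut-2-en-1-one, via prenylketene 6 (not isolated)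
Conditions: 3 (excess), Et3N, Et2O, 0 °C, slow addition of 5
Reagents that add atoms: none
Why: In this ketene–ynol ether (2+2) cycloaddition, Et3N dehydrochlorinates 5 to 6, whose carbonyl carbon bonds to the nucleophilic CH terminus of 3, so OMe ends on C3 and prenyl on C4 (racemic stereocentre, erased in step 7).

**Step 4**
Reactants: 8 3-methylbut-2-enal, 9 ethynylmagnesium bromide
Product: 10 rac-5-methylhex-4-en-1-yn-3-ol
Conditions: THF, 0 °C; sat. aq. NH4Cl
Reagents that add atoms: none
Why: This is 1,2-addition of an acetylide Grignard reagent to an enal, and the carbinol centre forms as a racemate that is erased in step 7.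

**Step 5**
Reactants: 10 rac-5-methylhex-4-en-1-yn-3-ol
Product: 11 rac-3-methoxy-5-methylhex-4-en-1-yne
Conditions: NaH, MeI, THF, 0 °C → rt
Reagents that add atoms: iodomethane, CI
Why: Williamson ether synthesis on the alkoxide installs a poor leaving group that should stay in place until a phenol is unveiled next to it.

**Step 6**
Reactants: 11 rac-3-methoxy-5-methylhex-4-en-1-yne
Product: 14 rac-triisopropyl[(3-methoxy-5-methylhex-4-en-1-yn-1-yl)oxy]silane, via lithium acetylide 12 (not isolated), via lithium ynolate 13 (not isolated)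
Conditions: n-BuLi, THF, −78 °C; LiOOt-Bu (from t-BuOOH + LiN(SiMe3)2), −78 → 0 °C; i-Pr3SiOTf, −78 °C; Et3N-deactivated silica
Reagents that add atoms: tert-butyl hydroperoxide, CC(C)(C)OO; triisopropylsilyl trifluoromethanesulfonate, CC(C)[Si](C(C)C)(C(C)C)OS(=O)(=O)C(F)(F)F
Why: Electrophilic oxygen transfer from the lithium peroxide to the acetylide gives the ynolate, which the bulky silyl triflate traps on oxygen, as in the established route from terminal alkynes to siloxyalkynes.

**Step 7**
Reactants: 7 rac-3-methoxy-4-(3-methylbut-2-en-1-yl)cyclobut-2-en-1-one, 14 rac-triisopropyl[(3-methoxy-5-methylhex-4-en-1-yn-1-yl)oxy]silane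
Product: 20 triisopropyl{[7-methoxy-2,2-dimethyl-8-(3-methylbut-2-en-1-yl)-2H-chromen-5-yl]oxy}silane, via vinylketene 15 (not isolated), via vinylcyclobutenone 16 (not isolated), via dienylketene 17 (not isolated), via phenol 18 (not isolated), via o-quinone methide 19 (not isolated)
Conditions: toluene, 4 Å MS, Ar, 80 → 110 °C (sealed tube)
Reagents that add atoms: none
Why: Proposed new method: heat opens 7 (4π, prenyl rotating outward) to vinylketene 15, the carbon-substituted, nucleophilic alkyne carbon of 14 attacks the ketene carbonyl carbon in a (2+2) cycloaddition to 16, and 4π opening to 17, 6π electrocyclization and tautomerization give phenol 18, whose benzylic and allylic methyl ether ortho to the new OH expels MeOH to o-quinone methide 19, which closes between its carbonyl oxygen and the CMe2 terminus. The closest known reaction types are the Danheiser benzannulation of cyclobutenones with siloxyalkynes (resorcinol monosilyl ethers, also with secondary allylic alkyne substituents) and the chromium carbene complex benzannulation/o-quinone methide/electrocyclization cascade of alkenyl propargyl ethers; new are their metal-free merger and the 3-alkoxycyclobutenone as vinylketene source. Ring A closes by 6π electrocyclization of 17 (bond C8–C8a), and the pyran ring closes by thermal disrotatory oxa-6π electrocyclization of the 1-oxatriene O=C8a–C4a=C4–C3=C2 of 19 (bond O1–C2), driven by rearomatization. No stereocentre is formed, and those of racemic 7 and 14 disappear. The step needs (2+2) rather than (4+2) reactivity of 15 (the normal behaviour of vinylketenes) and one orientation of 14 (fixed by the ynol ether polarity), which together put prenyl on C8, OMe on C7, H on C6 and OSi on C5; closure through the C8a oxygen and not the C5 oxygen is secured because only the former is unmasked, and the bulky OSi(i-Pr)3 turns the isobutenyl arm of 19 toward the carbonyl oxygen. The 4 Å sieves bind the MeOH so that it should not intercept ketenes 15 and 17, and the doubly ortho-substituted OH of 18 is too hindered to be acylated by them.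

**Step 8**
Reactants: 20 triisopropyl{[7-methoxy-2,2-dimethyl-8-(3-methylbut-2-en-1-yl)-2H-chromen-5-yl]oxy}silane
Product: 21 7-methoxy-2,2-dimethyl-8-(3-methylbut-2-en-1-yl)-2H-chromen-5-ol
Conditions: Bu4NF, AcOH (1:1), THF, 0 °C
Reagents that add atoms: none
Why: Fluoride cleaves the aryl silyl ether, and the AcOH buffer keeps the electron-rich phenoxide from building up.

**Step 9**
Reactants: 21 7-methoxy-2,2-dimethyl-8-(3-methylbut-2-en-1-yl)-2H-chromen-5-ol
Product: 22 7-methoxy-5-(methoxymethoxy)-2,2-dimethyl-8-(3-methylbut-2-en-1-yl)-2H-chromene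
Conditions: MOMCl, i-Pr2NEt, CH2Cl2, 0 °C → rt
Reagents that add atoms: chloromethyl methyl ether, COCCl
Why: MOM protection of the phenol turns O5 into a strong directing group for the metalation that follows.

**Step 10**
Reactants: 22 7-methoxy-5-(methoxymethoxy)-2,2-dimethyl-8-(3-methylbut-2-en-1-yl)-2H-chromene, 23 1,4-dimethylpiperazine-2,3-dione, 24 1-bromo-4-(methoxymethoxy)benzene
Product: 29 1-[7-methoxy-5-(methoxymethoxy)-2,2-dimethyl-8-(3-methylbut-2-en-1-yl)-2H-chromen-6-yl]-2-[4-(methoxymethoxy)phenyl]ethane-1,2-dione, via 6-lithiochromene 25 (not isolated), via monoadduct alkoxide 26 (not isolated), via aryllithium 27 (not isolated), via bisadduct dialkoxide 28 (not isolated)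
Conditions: 22, n-BuLi, THF, 0 °C; 23, −78 → 0 °C; 27 (from 24, n-BuLi, THF, −78 °C, second flask), −78 °C → rt; 1 M aq. HCl, 0 °C
Reagents that add atoms: none
Why: Directed ortho-metalation at C6 (the only ring A C–H, flanked by OMOM and OMe) is followed by sequential addition of two different aryllithiums to the cyclic oxamide 23, whose tetrahedral adducts 26 and 28 hold until acid hydrolysis releases the unsymmetrical 1,2-diketone, a known α-dione synthesis.

**Step 11**
Reactants: 29 1-[7-methoxy-5-(methoxymethoxy)-2,2-dimethyl-8-(3-methylbut-2-en-1-yl)-2H-chromen-6-yl]-2-[4-(methoxymethoxy)phenyl]ethane-1,2-dione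
Product: 30 1-[5-hydroxy-7-methoxy-2,2-dimethyl-8-(3-methylbut-2-en-1-yl)-2H-chromen-6-yl]-2-(4-hydroxyphenyl)ethane-1,2-dione (target)
Conditions: 3 M aq. HCl, THF, 40 °C
Reagents that add atoms: none
Why: Acid hydrolysis removes both MOM acetals (the one ortho to the carbonyl being especially labile), and the prenyl group, flanked only by OMe and O1, has no free ortho OH onto which it could cyclize.

**Compound list**
1 | 2-chloro-1,1-dimethoxyethane | COC(CCl)OC | starting material
2 | sodium methoxyacetylide | [Na+].[C-]#COC | intermediate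
3 | methoxyethyne | C#COC | intermediate
4 | 5-methylhex-4-enoic acid | CC(C)=CCCC(=O)O | starting material
5 | 5-methylhex-4-enoyl chloride | CC(C)=CCCC(=O)Cl | intermediate
6 | prenylketene (5-methylhexa-1,4-dien-1-one) | CC(C)=CCC=C=O | intermediate
7 | rac-3-methoxy-4-(3-methylbut-2-en-1-yl)cyclobut-2-en-1-one | COC1=CC(=O)C1CC=C(C)C | intermediate
8 | 3-methylbut-2-enal | CC(C)=CC=O | starting material
9 | ethynylmagnesium bromide | C#C[Mg]Br | starting material
10 | rac-5-methylhex-4-en-1-yn-3-ol | C#CC(O)C=C(C)C | intermediate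
11 | rac-3-methoxy-5-methylhex-4-en-1-yne | C#CC(OC)C=C(C)C | intermediate
12 | lithium acetylide of 11 | [Li]C#CC(OC)C=C(C)C | intermediate
13 | lithium 3-methoxy-5-methylhex-4-en-1-yn-1-olate | [Li+].[O-]C#CC(OC)C=C(C)C | intermediate
14 | rac-triisopropyl[(3-methoxy-5-methylhex-4-en-1-yn-1-yl)oxy]silane | CC(C)[Si](C(C)C)(C(C)C)OC#CC(OC)C=C(C)C | intermediate
15 | (3Z)-3-methoxy-7-methylocta-1,3,6-trien-1-one (vinylketene) | O=C=C/C(OC)=C/CC=C(C)C | intermediate
16 | 4-[(1Z)-1-methoxy-5-methylhexa-1,4-dien-1-yl]-2-(1-methoxy-3-methylbut-2-en-1-yl)-3-[(triisopropylsilyl)oxy]cyclobut-2-en-1-one (diastereomer mixture) | O=C1C(C(OC)C=C(C)C)=C(O[Si](C(C)C)(C(C)C)C(C)C)C1/C(OC)=C/CC=C(C)C | intermediate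
17 | (3E,5Z)-5-methoxy-2-(1-methoxy-3-methylbut-2-en-1-yl)-9-methyl-3-[(triisopropylsilyl)oxy]deca-1,3,5,8-tetraen-1-one (dienylketene) | O=C=C(C(OC)C=C(C)C)/C(O[Si](C(C)C)(C(C)C)C(C)C)=C\C(OC)=C\CC=C(C)C | intermediate
18 | rac-5-methoxy-2-(1-methoxy-3-methylbut-2-en-1-yl)-6-(3-methylbut-2-en-1-yl)-3-[(triisopropylsilyl)oxy]phenol | COc1cc(O[Si](C(C)C)(C(C)C)C(C)C)c(C(OC)C=C(C)C)c(O)c1CC=C(C)C | intermediate
19 | (6Z)-3-methoxy-6-(3-methylbut-2-en-1-ylidene)-2-(3-methylbut-2-en-1-yl)-5-[(triisopropylsilyl)oxy]cyclohexa-2,4-dien-1-one | O=C1C(CC=C(C)C)=C(OC)C=C(O[Si](C(C)C)(C(C)C)C(C)C)/C1=C/C=C(C)C | intermediate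
20 | triisopropyl{[7-methoxy-2,2-dimethyl-8-(3-methylbut-2-en-1-yl)-2H-chromen-5-yl]oxy}silane | COc1cc(O[Si](C(C)C)(C(C)C)C(C)C)c2C=CC(C)(C)Oc2c1CC=C(C)C | intermediate
21 | 7-methoxy-2,2-dimethyl-8-(3-methylbut-2-en-1-yl)-2H-chromen-5-ol | COc1cc(O)c2C=CC(C)(C)Oc2c1CC=C(C)C | intermediate
22 | 7-methoxy-5-(methoxymethoxy)-2,2-dimethyl-8-(3-methylbut-2-en-1-yl)-2H-chromene | COc1cc(OCOC)c2C=CC(C)(C)Oc2c1CC=C(C)C | intermediate
23 | 1,4-dimethylpiperazine-2,3-dione | CN1CCN(C)C(=O)C1=O | starting material
24 | 1-bromo-4-(methoxymethoxy)benzene | COCOc1ccc(Br)cc1 | starting material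
25 | [7-methoxy-5-(methoxymethoxy)-2,2-dimethyl-8-(3-methylbut-2-en-1-yl)-2H-chromen-6-yl]lithium | [Li]c1c(OC)c(CC=C(C)C)c2OC(C)(C)C=Cc2c1OCOC | intermediate
26 | lithium 2-(chromen-6-yl)-1,4-dimethyl-3-oxopiperazin-2-olate (racemic monoadduct) | [Li+].[O-]C1(N(C)CCN(C)C1=O)c1c(OC)c(CC=C(C)C)c2OC(C)(C)C=Cc2c1OCOC | intermediate
27 | [4-(methoxymethoxy)phenyl]lithium | [Li]c1ccc(OCOC)cc1 | intermediate
28 | dilithium 2-(chromen-6-yl)-3-[4-(methoxymethoxy)phenyl]-1,4-dimethylpiperazine-2,3-diolate (diastereomer mixture) | [Li+].[Li+].[O-]C1(N(C)CCN(C)C1([O-])c1ccc(OCOC)cc1)c1c(OC)c(CC=C(C)C)c2OC(C)(C)C=Cc2c1OCOC | intermediate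
29 | 1-[7-methoxy-5-(methoxymethoxy)-2,2-dimethyl-8-(3-methylbut-2-en-1-yl)-2H-chromen-6-yl]-2-[4-(methoxymethoxy)phenyl]ethane-1,2-dione | COCOc1ccc(cc1)C(=O)C(=O)c1c(OC)c(CC=C(C)C)c2OC(C)(C)C=Cc2c1OCOC | intermediate
30 | 1-[5-hydroxy-7-methoxy-2,2-dimethyl-8-(3-methylbut-2-en-1-yl)-2H-chromen-6-yl]-2-(4-hydroxyphenyl)ethane-1,2-dione | COc1c(CC=C(C)C)c2c(c(O)c1C(=O)C(=O)c1ccc(O)cc1)C=CC(C)(C)O2 | target

Total step count: 11. Longest linear sequence: 8 (steps 4, 5, 6, 7, 8, 9, 10, 11).

**Steps most likely to fail**

**Step 7.**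
- What may go wrong:
  - The electrocyclic opening of the donor-stabilised cyclobutenone may be too slow.
  - The liberated methanol may intercept the ketenes.
  - The propargylic ether may ionise before the benzannulation has run.
- Fallback: it uses known chemistry only, sets out from 8 and comes back at 21.
  - Commercial 5-methoxyresorcinol is condensed with 8 (ethylenediammonium diacetate, toluene, reflux; Knoevenagel condensation followed by oxa-6π electrocyclization). This should give 7-methoxy-2,2-dimethyl-2H-chromen-5-ol F1, which is separated from its 5-methoxy-7-ol regioisomer.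
  - O-Prenylation (prenyl bromide, K2CO3, acetone) gives 7-methoxy-2,2-dimethyl-5-[(3-methylbut-2-en-1-yl)oxy]-2H-chromene F2.
  - Heating F2 in N,N-diethylaniline at about 200 °C should trigger an aromatic Claisen rearrangement to C6 followed by a Cope rearrangement to C8. This delivers the normal prenyl group para to the freed OH, that is 21.

**Step 10.**
- What may go wrong:
  - Deprotonation at the benzylic and allylic CH2 of the prenyl group may compete with metalation at C6.
  - Incomplete first addition would then lead to scrambling in the sequential addition.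
- Fallback: it sets out from 21 and comes back at 25, replacing C–H deprotonation by halogen–metal exchange.
  - Ortho-selective bromination of the phenol (NBS, cat. i-Pr2NH, CH2Cl2, −78 °C) at its only free ring position should give 6-bromo-7-methoxy-2,2-dimethyl-8-(3-methylbut-2-en-1-yl)-2H-chromen-5-ol F3.
  - MOM protection (MOMCl, i-Pr2NEt) gives 6-bromo-7-methoxy-5-(methoxymethoxy)-2,2-dimethyl-8-(3-methylbut-2-en-1-yl)-2H-chromene F4.
  - Bromine–lithium exchange (n-BuLi, THF, −78 °C) gives 25, which continues as in step 10.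

**Step 6.**
- What may go wrong:
  - Oxygen transfer from the peroxide to the acetylide may be incomplete.
  - C-silylation of the ynolate to a silylketene may compete with O-silylation.
- Fallback: it sets out from 8 and comes back at 21. The ynol C–O bond is taken from an alcohol, and the C–C bond is made by acetylide addition.
  - 2-(Trimethylsilyl)ethanol is added to trichloroethene (KH, THF) to give {2-[(E)-1,2-dichloroethenyloxy]ethyl}trimethylsilane F5.
  - Treatment with n-BuLi (2.2 equiv, −78 → −40 °C), then 8, then MeI/DMPU in the same flask should give rac-{2-[(3-methoxy-5-methylhex-4-en-1-yn-1-yl)oxy]ethyl}trimethylsilane F6.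
  - F6 and 7 are taken through the conditions of step 7 to {2-[(7-methoxy-2,2-dimethyl-8-(3-methylbut-2-en-1-yl)-2H-chromen-5-yl)oxy]ethyl}trimethylsilane F7.
  - Bu4NF (DMF, 60 °C) fragments the 2-silylethyl ether to 21.

**Further compounds**
F1 | step 7 | 7-methoxy-2,2-dimethyl-2H-chromen-5-ol | COc1cc(O)c2C=CC(C)(C)Oc2c1
F2 | step 7 | 7-methoxy-2,2-dimethyl-5-[(3-methylbut-2-en-1-yl)oxy]-2H-chromene | COc1cc(OCC=C(C)C)c2C=CC(C)(C)Oc2c1
F3 | step 10 | 6-bromo-7-methoxy-2,2-dimethyl-8-(3-methylbut-2-en-1-yl)-2H-chromen-5-ol | COc1c(Br)c(O)c2C=CC(C)(C)Oc2c1CC=C(C)C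
F4 | step 10 | 6-bromo-7-methoxy-5-(methoxymethoxy)-2,2-dimethyl-8-(3-methylbut-2-en-1-yl)-2H-chromene | COc1c(Br)c(OCOC)c2C=CC(C)(C)Oc2c1CC=C(C)C
F5 | step 6 | {2-[(E)-1,2-dichloroethenyloxy]ethyl}trimethylsilane | C[Si](C)(C)CCO/C(Cl)=C\Cl
F6 | step 6 | rac-{2-[(3-methoxy-5-methylhex-4-en-1-yn-1-yl)oxy]ethyl}trimethylsilane | C[Si](C)(C)CCOC#CC(OC)C=C(C)C
F7 | step 6 | {2-[(7-methoxy-2,2-dimethyl-8-(3-methylbut-2-en-1-yl)-2H-chromen-5-yl)oxy]ethyl}trimethylsilane | COc1cc(OCC[Si](C)(C)C)c2C=CC(C)(C)Oc2c1CC=C(C)C
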